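Per millimole of L in a litre, the next run should be the recipe that ends with the most L.X.

    L + X → L.X (k1 = 12.9 L mol⁻¹ s⁻¹)
    L ⇌ G (K2 = 2.9, k2 = 0.108 s⁻¹)
    X + G → X.G (k3 = 27.6 L mol⁻¹ s⁻¹)
    2 L → L2 (k4 = 3.34 L mol⁻¹ s⁻¹)

all flasks: time 3.0 min
- west: L 1.0 mM (fed, over 2.5 min); X 1.00 equiv; all else is in the flask from the start; the feed brings no volume worth counting
- north-east: L 1.0 mM; X 1.00 equiv; everything together at the start
- south: L 1.0 mM; X 1.00 equiv (fed, over 2.5 min); all else is in the flask from the start; the feed brings no volume worth counting

- the flask with the highest amount of L.X, in percent of the L charged ("all alike" if they lie within 1.5 percentage points) (west / north-east / south / all alike)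
- final L.X, as a percentage of the L charged, in west
- final L.X, as a percentage of the L charged, in north-east
- final L.X, as a percentage of the L charged, in south

- percentages count the L that a species holds: one L2 counts as two
- a doubled species enters its step squared and goes two at a time
- run time (west): 3.0 min

X is used on two paths, directly on L and through G, so the reckoning needs two things: the X used by the end and the part of it that ends as L.X. In north-east, L starts with no G beside it and relaxes towards G in 6.89 s, the reciprocal of the sum of the forward and return rate constants. X at its charge of 1.00 mM takes G at 0.0276 s⁻¹, slower than that relaxation, so the reckoning holds G over L at K2 afterwards, and the part of the X used that ends as L.X is then 13.9 %. Before that, L stands above its equilibrium part, and the reckoning keeps 6.60 % of the L charged as the head start: the L.X made from that excess of L while it relaxes, with X at its charge.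

The reckoning here gives west the same head start, still with X at its charge. In south, X comes in over 2.5 min, much longer than the relaxation, so south gets no head start. The X used follows a second-order law with the mean constant of the relaxed pool of L and G, 23.8 L mol⁻¹ s⁻¹, and L2 is set aside. In north-east that gives 81.1 % of X used over the whole time, while a fed flask counts the mean age of its feed, which gives 71.4 %. L.X, the head start plus the relaxed part of the remaining X used, then comes to 16.9 % in north-east, 15.6 % in west and 9.92 % in south. North-east is the recipe to charge.

The forecast also names north-east, with 15.5 % in west, 19 % in north-east and 11 % in south, higher than this reckoning in north-east and in south, and says: “Feeding X into pre-equilibrated L gives the least L.X”.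

The flask gives north-east, with 14.8 % in west, 17.6 % in north-east and 9.50 % in south. L.X over L.X plus X.G reads 22.3 % in north-east and 22.3 % in west, with 78.8 % and 66.5 % of X used, and 14.6 % in south. For the neighbour charged with 1.7 mM of L and its equivalent of X, the head start comes to 11.2 %, the same reckoning gives 21.9 %, and that flask ends with 21.9 % of L.X.

(The constants were set for the occasion.)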